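## Retrosynthetic overview

1. Locants are cembrane locants (ring C1–C14; C15 is the carbinol carbon on C1; C18, C19, C20 are the methyls on C4, C8, C12). The target is (1R,3Z,7S,8R,10R,11E)-7,8-epoxy-15-hydroxycembra-3,11-dien-10-yl acetate.
2. Last ring formed: the oxirane (O, C7, C8), by 3-exo-tet closure of the C8 alkoxide onto a C7 mesylate of a 7R,8R diol. The diol comes from reagent-controlled reduction of an 8-hydroxy-7-ketone, itself from carbon dioxide-relayed hydration of a ring alkyne C6≡C7 steered by the free C8 hydroxyl.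
3. First ring formed: the 14-membered carbocycle, by ring-closing alkyne metathesis of an open-chain diyne, which forms C6–C7 at the alkyne oxidation level. The two methyl caps are the activating groups and leave as but-2-yne.
4. Enabling feature: oxirane carbon C7 is a CH lying between methylene C6 and the fully substituted oxirane carbon C8 (bears C19 and O, no hydrogen). C6–C7 can therefore be carried as the triple bond of a tertiary propargylic alcohol whose oxygen later directs oxygenation to C7. The other ring unsaturations (Z C3=C4, E C11=C12) are trisubstituted olefins that alkyne metathesis leaves alone.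
5. The diyne is joined at C10–C11 from fragment A (C1–C6 and C11–C15; C1 from (R)-α-terpineol, Z C3=C4 by Still–Gennari olefination) and fragment B (C7–C10; C8 by Sharpless epoxidation). C10 is set by Noyori transfer hydrogenation of the ynone, and E C11=C12 by hydroalumination, iodination and Negishi methylation.

Key step: step 20

Assumption: compounds 1 and 13 are taken as commercial in high enantiomeric and geometric purity, and the tartrate face rule and the transfer-hydrogenation model are assumed to hold for these substrates as for their closest analogues.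

## Route

Step 1
Reactants: 1 (R)-(+)-α-terpineol
Product: 2 triethyl({2-[(1R)-4-methylcyclohex-3-en-1-yl]propan-2-yl}oxy)silane
Conditions: Et3SiOTf, 2,6-lutidine, CH2Cl2, 0 °C
Reagents that add atoms: triethylsilyl trifluoromethanesulfonate (CC[Si](CC)(CC)OS(=O)(=O)C(F)(F)F)
Why: Silylation of a tertiary alcohol with a silyl triflate and a hindered pyridine base is a standard protection that masks the C15 hydroxyl against the bases, hydrides and organometallics used up to step 20; the C1 stereocenter is taken from the chiral pool and is not touched.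

Step 2
Reactants: 2 triethyl({2-[(1R)-4-methylcyclohex-3-en-1-yl]propan-2-yl}oxy)silane
Product: 4 (3R)-6-oxo-3-{2-[(triethylsilyl)oxy]propan-2-yl}heptanal, via ozonide 3 (not isolated)
Conditions: O3, CH2Cl2, −78 °C; then PPh3, −78 °C to rt
Reagents that add atoms: ozone ([O-][O+]=O)
Why: Ozonolysis with reductive work-up cleaves the only olefin of 2, so the cyclohexene opens to a chain carrying the aldehyde (future C3) and the methyl ketone (future C12) on the two arms of the untouched stereocenter.

Step 3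
Reactants: 4 (3R)-6-oxo-3-{2-[(triethylsilyl)oxy]propan-2-yl}heptanal
Product: 5 ethyl (2Z,5R)-2-methyl-8-oxo-5-{2-[(triethylsilyl)oxy]propan-2-yl}non-2-enoate
Conditions: ethyl 2-[bis(2,2,2-trifluoroethoxy)phosphoryl]propanoate, KN(SiMe3)2, 18-crown-6, THF, −78 °C
Reagents that add atoms: ethyl 2-[bis(2,2,2-trifluoroethoxy)phosphoryl]propanoate (CCOC(=O)C(C)P(=O)(OCC(F)(F)F)OCC(F)(F)F)
Why: The Still–Gennari variant of the Horner–Wadsworth–Emmons reaction (electron-poor phosphonate, dissociated potassium ion, kinetic control) should give the Z trisubstituted enoate, and the preformed phosphonate anion attacks the aldehyde far faster than the methyl ketone.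

Step 4
Reactants: 5 ethyl (2Z,5R)-2-methyl-8-oxo-5-{2-[(triethylsilyl)oxy]propan-2-yl}non-2-enoate
Product: 7 ethyl (2Z,5R)-2-methyl-5-{2-[(triethylsilyl)oxy]propan-2-yl}-8-{[(trifluoromethyl)sulfonyl]oxy}nona-2,8-dienoate, via lithium enolate 6 (not isolated)
Conditions: LiN(iPr)2, THF, −78 °C; then PhNTf2, −78 to 0 °C
Reagents that add atoms: N-phenylbis(trifluoromethanesulfonimide) (O=S(=O)(N(c1ccccc1)S(=O)(=O)C(F)(F)F)C(F)(F)F)
Why: Kinetic deprotonation of a methyl ketone by the lithium amide at low temperature occurs at the methyl group and O-triflation of the enolate gives the terminal enol triflate (enol triflate formation), the α-methyl enoate being much slower to react with the hindered base.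

Step 5
Reactants: 7 ethyl (2Z,5R)-2-methyl-5-{2-[(triethylsilyl)oxy]propan-2-yl}-8-{[(trifluoromethyl)sulfonyl]oxy}nona-2,8-dienoate
Product: 8 (5R,7Z)-9-hydroxy-8-methyl-5-{2-[(triethylsilyl)oxy]propan-2-yl}nona-1,7-dien-2-yl trifluoromethanesulfonate
Conditions: iBu2AlH, CH2Cl2, −78 °C; aqueous Rochelle salt
Reagents that add atoms: none
Why: Diisobutylaluminium hydride reduces the conjugated ester by 1,2-hydride delivery to the allylic alcohol without touching the enol triflate or the silyl ether, and the Z geometry is retained.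

Step 6
Reactants: 8 (5R,7Z)-9-hydroxy-8-methyl-5-{2-[(triethylsilyl)oxy]propan-2-yl}nona-1,7-dien-2-yl trifluoromethanesulfonate
Product: 9 (5R,7Z)-9-bromo-8-methyl-5-{2-[(triethylsilyl)oxy]propan-2-yl}nona-1,7-dien-2-yl trifluoromethanesulfonate
Conditions: CBr4, PPh3, CH2Cl2, 0 °C
Reagents that add atoms: tetrabromomethane (BrC(Br)(Br)Br)
Why: The Appel reaction converts the primary allylic alcohol into the bromide under neutral conditions with retention of the Z olefin geometry.

Step 7
Reactants: 9 (5R,7Z)-9-bromo-8-methyl-5-{2-[(triethylsilyl)oxy]propan-2-yl}nona-1,7-dien-2-yl trifluoromethanesulfonate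
Product: 10 (5R,7Z)-8-methyl-5-{2-[(triethylsilyl)oxy]propan-2-yl}dodeca-1,7-dien-10-yn-2-yl trifluoromethanesulfonate
Conditions: CH3C≡CMgBr, CuBr·SMe2 (10 mol %), THF, −20 to 0 °C
Reagents that add atoms: prop-1-ynylmagnesium bromide (CC#C[Mg]Br)
Why: Copper-catalysed substitution of a primary allylic bromide by an alkynyl Grignard reagent occurs at the unsubstituted alpha carbon and gives the skipped enyne with retention of the Z geometry, installing the methyl-capped alkyne whose inner carbon becomes C6.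

Step 8
Reactants: 10 (5R,7Z)-8-methyl-5-{2-[(triethylsilyl)oxy]propan-2-yl}dodeca-1,7-dien-10-yn-2-yl trifluoromethanesulfonate
Product: 12 triethyl({2-[(5R,7Z)-8-methyldodec-7-ene-1,10-diyn-5-yl]propan-2-yl}oxy)silane, via lithium acetylide 11 (not isolated)
Conditions: LiN(iPr)2 (2.5 equiv), THF, −78 °C; aqueous NH4Cl at −78 °C
Reagents that add atoms: none
Why: Base-induced elimination of triflate from a terminal enol triflate is a standard alkyne synthesis; the excess amide holds the new terminal alkyne as its lithium acetylide until the cold protic quench, and holding the temperature at −78 °C should leave the doubly activated C5 methylene of the skipped enyne unmetalated.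

Step 9
Reactants: 13 (2E)-3-methylpent-2-en-4-yn-1-ol
Product: 14 [(2S,3S)-3-ethynyl-3-methyloxiran-2-yl]methanol
Conditions: Ti(OiPr)4 (10 mol %), L-(+)-diisopropyl tartrate (12 mol %), tBuOOH, 4 Å molecular sieves, CH2Cl2, −20 °C
Reagents that add atoms: tert-butyl hydroperoxide (CC(C)(C)OO)
Why: Sharpless asymmetric epoxidation of a 3,3-disubstituted E allylic alcohol delivers oxygen to one olefin face under control of the tartrate ligand (L-(+)-tartrate should give the 2S,3S epoxide, as for its closest analogues), which fixes the configuration of the future C8 carbinol.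

Step 10
Reactants: 14 [(2S,3S)-3-ethynyl-3-methyloxiran-2-yl]methanol
Product: 15 (3R)-3-methylpent-4-yne-1,3-diol
Conditions: NaAlH2(OCH2CH2OMe)2 (Red-Al), THF, −20 to 0 °C; aqueous Rochelle salt
Reagents that add atoms: none
Why: The alkoxide-bound aluminium hydride delivers hydride intramolecularly to C2 of the 2,3-epoxy alcohol (directed reductive epoxide opening; the quaternary C3 cannot be attacked in an SN2 sense), giving the 1,3-diol with the C3–O bond and its stereocenter untouched, while low temperature and a small excess of hydride keep alkyne hydroalumination and SN2′ opening in check.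

Step 11
Reactants: 15 (3R)-3-methylpent-4-yne-1,3-diol
Product: 16 (3R)-3-methyl-1,3-bis[(triethylsilyl)oxy]pent-4-yne
Conditions: Et3SiOTf (2.5 equiv), 2,6-lutidine, CH2Cl2, 0 °C
Reagents that add atoms: triethylsilyl trifluoromethanesulfonate (CC[Si](CC)(CC)OS(=O)(=O)C(F)(F)F)
Why: Silyl triflate silylation protects the primary and the tertiary propargylic hydroxyl alike, which is needed for the acetylide chemistry of steps 12 and 14 and for the hydroalumination of step 17.

Step 12
Reactants: 16 (3R)-3-methyl-1,3-bis[(triethylsilyl)oxy]pent-4-yne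
Product: 18 (3R)-3-methyl-1,3-bis[(triethylsilyl)oxy]hex-4-yne, via lithium acetylide 17 (not isolated)
Conditions: nBuLi, THF, −78 °C; then MeI, −78 °C to rt
Reagents that add atoms: iodomethane (CI)
Why: Deprotonation of the terminal alkyne and C-methylation of the lithium acetylide (acetylide alkylation) installs the methyl cap required for alkyne metathesis.

Step 13
Reactants: 18 (3R)-3-methyl-1,3-bis[(triethylsilyl)oxy]hex-4-yne
Product: 19 (3R)-3-methyl-3-[(triethylsilyl)oxy]hex-4-ynal
Conditions: (COCl)2, DMSO, CH2Cl2, −78 to −40 °C; then Et3N, −78 °C to rt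
Reagents that add atoms: none
Why: Under Swern conditions a primary triethylsilyl ether is cleaved by the chlorosulfonium salt and oxidised directly to the aldehyde, whereas the hindered tertiary silyl ether is inert (oxidative deprotection).

Step 14
Reactants: 12 triethyl({2-[(5R,7Z)-8-methyldodec-7-ene-1,10-diyn-5-yl]propan-2-yl}oxy)silane; 19 (3R)-3-methyl-3-[(triethylsilyl)oxy]hex-4-ynal
Product: 21 (4R,6RS,11R,13Z)-4,14-dimethyl-4-[(triethylsilyl)oxy]-11-{2-[(triethylsilyl)oxy]propan-2-yl}octadec-13-ene-2,7,16-triyn-6-ol, via bromomagnesium acetylide 20 (not isolated)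
Conditions: EtMgBr, THF, 0 °C to rt; then 19, −78 to 0 °C; aqueous NH4Cl
Reagents that add atoms: none
Why: Ethylmagnesium bromide removes only the terminal alkyne proton of 12 (a Grignard base does not metalate the doubly activated C5 methylene), and 1,2-addition of the alkynylmagnesium bromide to the aldehyde at low temperature outruns enolisation and joins the two fragments at C10–C11 (acetylide addition to an aldehyde); the new C10 carbinol forms as both epimers, which does not matter because it is oxidised in step 15.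

Step 15
Reactants: 21 (4R,6RS,11R,13Z)-4,14-dimethyl-4-[(triethylsilyl)oxy]-11-{2-[(triethylsilyl)oxy]propan-2-yl}octadec-13-ene-2,7,16-triyn-6-ol
Product: 22 (4R,11R,13Z)-4,14-dimethyl-4-[(triethylsilyl)oxy]-11-{2-[(triethylsilyl)oxy]propan-2-yl}octadec-13-ene-2,7,16-triyn-6-one
Conditions: Dess–Martin periodinane, NaHCO3, CH2Cl2, rt
Reagents that add atoms: none
Why: Dess–Martin oxidation of a propargylic alcohol under buffered conditions gives the ynone without beta-elimination of the silyloxy group.

Step 16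
Reactants: 22 (4R,11R,13Z)-4,14-dimethyl-4-[(triethylsilyl)oxy]-11-{2-[(triethylsilyl)oxy]propan-2-yl}octadec-13-ene-2,7,16-triyn-6-one
Product: 23 (4R,6R,11R,13Z)-4,14-dimethyl-4-[(triethylsilyl)oxy]-11-{2-[(triethylsilyl)oxy]propan-2-yl}octadec-13-ene-2,7,16-triyn-6-ol
Conditions: Ru[(R,R)-TsNCHPhCHPhNH](p-cymene) (2 mol %), iPrOH, rt
Reagents that add atoms: none
Why: Noyori asymmetric transfer hydrogenation of alkynyl ketones is catalyst-controlled, the alkyne taking the place of the aryl group in the usual model, so the R,R catalyst should set the 10R carbinol (cembrane locant) regardless of the remote C1 and C8 centers and without reducing any triple bond.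

Step 17
Reactants: 23 (4R,6R,11R,13Z)-4,14-dimethyl-4-[(triethylsilyl)oxy]-11-{2-[(triethylsilyl)oxy]propan-2-yl}octadec-13-ene-2,7,16-triyn-6-ol
Product: 25 (4R,6R,7Z,11R,13Z)-8-iodo-4,14-dimethyl-4-[(triethylsilyl)oxy]-11-{2-[(triethylsilyl)oxy]propan-2-yl}octadeca-7,13-diene-2,16-diyn-6-ol, via alkenylaluminate 24 (not isolated)
Conditions: NaAlH2(OCH2CH2OMe)2 (Red-Al), THF, 0 °C to rt; then I2, THF, −78 °C
Reagents that add atoms: iodine (II)
Why: Hydroxyl-directed trans-hydroalumination of the propargylic alkoxide places aluminium on the distal carbon C12 in a five-membered alkenylaluminate, and iodinolysis with retention gives the Z iodoalkene (C10 and iodine cis); the two other alkynes have no free propargylic hydroxyl and should not react.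

Step 18
Reactants: 25 (4R,6R,7Z,11R,13Z)-8-iodo-4,14-dimethyl-4-[(triethylsilyl)oxy]-11-{2-[(triethylsilyl)oxy]propan-2-yl}octadeca-7,13-diene-2,16-diyn-6-ol
Product: 26 (4R,6R,7E,11R,13Z)-4,8,14-trimethyl-4-[(triethylsilyl)oxy]-11-{2-[(triethylsilyl)oxy]propan-2-yl}octadeca-7,13-diene-2,16-diyn-6-ol
Conditions: MeZnCl (3 equiv), Pd(PPh3)4 (5 mol %), THF, rt
Reagents that add atoms: methylzinc chloride (C[Zn]Cl)
Why: Negishi coupling replaces iodine by methyl with retention of olefin geometry, giving the E trisubstituted C11=C12 olefin with C20 cis to C10.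

Step 19
Reactants: 26 (4R,6R,7E,11R,13Z)-4,8,14-trimethyl-4-[(triethylsilyl)oxy]-11-{2-[(triethylsilyl)oxy]propan-2-yl}octadeca-7,13-diene-2,16-diyn-6-ol
Product: 27 (4R,6R,7E,11R,13Z)-4,8,14-trimethyl-4-[(triethylsilyl)oxy]-11-{2-[(triethylsilyl)oxy]propan-2-yl}octadeca-7,13-diene-2,16-diyn-6-yl acetate
Conditions: Ac2O, pyridine, 4-(dimethylamino)pyridine (cat.), CH2Cl2, 0 °C to rt
Reagents that add atoms: acetic anhydride (CC(=O)OC(C)=O)
Why: Acylation of the only free hydroxyl installs the C10 acetate of the target at a stage where no selectivity question arises.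

Step 20
Reactants: 27 (4R,6R,7E,11R,13Z)-4,8,14-trimethyl-4-[(triethylsilyl)oxy]-11-{2-[(triethylsilyl)oxy]propan-2-yl}octadeca-7,13-diene-2,16-diyn-6-yl acetate
Product: 28 (1R,3Z,8R,10R,11E)-8,15-bis[(triethylsilyl)oxy]cembra-3,11-dien-6-yn-10-yl acetate
Conditions: [Mo(≡CC6H4OMe-4)(OSiPh3)3] (10 mol %), 5 Å molecular sieves, toluene (0.002 M), 80 °C
Reagents that add atoms: none
Why: The molybdenum alkylidyne exchanges with each methyl-capped triple bond by [2+2] cycloaddition and cycloreversion through metallacyclobutadienes, loading first at the unhindered C6 end and then closing on the C7 end, while the but-2-yne set free is trapped by the 5 Å sieves so that closure is driven forward. The closest known reaction type is ring-closing alkyne metathesis of bis(methyl-capped) diynes to twelve- to twenty-membered cycloalkynes that carry propargylic oxygen substituents, esters and olefins. The 14-membered carbocycle, the only ring formed here, closes by metathesis between C6 and C7 under high dilution and not by a polar exo or endo attack, and the Z C3=C4 olefin, the C1 branch and the quaternary C8 put turns into the chain that bring the two ends together. No stereocenter is created (C6 and C7 become sp carbons), and C1, C8, C10 and both olefin geometries are untouched because the alkylidyne does not react with olefins, esters or silyl ethers. The step needs chemoselectivity for the two terminal triple bonds, secured because C11≡C12 was converted into the olefin in steps 17 and 18 and the remaining olefins are trisubstituted, and ring closure over oligomerisation, secured by dilution; the main hazard is slow engagement of the neopentyl-type alkyne at C7.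

Step 21
Reactants: 28 (1R,3Z,8R,10R,11E)-8,15-bis[(triethylsilyl)oxy]cembra-3,11-dien-6-yn-10-yl acetate
Product: 29 (1R,3Z,8R,10R,11E)-8,15-dihydroxycembra-3,11-dien-6-yn-10-yl acetate
Conditions: HF·pyridine, pyridine, THF, 0 °C to rt
Reagents that add atoms: none
Why: Buffered hydrogen fluoride cleaves both tertiary triethylsilyl ethers (fluoride desilylation) under non-basic conditions that leave the allylic acetate, the olefins and the cycloalkyne intact.

Step 22
Reactants: 29 (1R,3Z,8R,10R,11E)-8,15-dihydroxycembra-3,11-dien-6-yn-10-yl acetate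
Product: 31 (1R,3Z,8R,10R,11E)-8,15-dihydroxy-7-oxocembra-3,11-dien-10-yl acetate, via alkylidene carbonate 30 (not isolated)
Conditions: AgOAc (10 mol %), DBU, CO2 (1 MPa), MeCN, rt; then H2O, 40 °C
Reagents that add atoms: carbon dioxide (O=C=O); water (O)
Why: Silver-catalysed carboxylative cyclisation of a tertiary propargylic alcohol is a 5-exo-dig anti-oxymetalation that can deliver the carbonate oxygen only to the proximal alkyne carbon C7, and hydrolysis of the enol carbonate with loss of carbon dioxide unmasks the C7 ketone (carbon dioxide-relayed regioselective alkyne hydration); C8 is not involved.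

Step 23
Reactants: 31 (1R,3Z,8R,10R,11E)-8,15-dihydroxy-7-oxocembra-3,11-dien-10-yl acetate
Product: 32 (1R,3Z,7R,8R,10R,11E)-7,8,15-trihydroxycembra-3,11-dien-10-yl acetate
Conditions: (S)-2-methyl-CBS-oxazaborolidine (1 equiv), BH3·SMe2, THF, −30 °C; MeOH quench
Reagents that add atoms: none
Why: In this Corey–Bakshi–Shibata reduction the ketone is flanked by the fully substituted C8 (large) and the C6 methylene (small), so the S oxazaborolidine should deliver hydride to give the 7R carbinol under reagent control, the free hydroxyls being converted into borate esters by the excess borane.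

Step 24
Reactants: 32 (1R,3Z,7R,8R,10R,11E)-7,8,15-trihydroxycembra-3,11-dien-10-yl acetate
Product: 34 (1R,3Z,7S,8R,10R,11E)-7,8-epoxy-15-hydroxycembra-3,11-dien-10-yl acetate, via mesylate 33 (not isolated)
Conditions: MsCl, Et3N, CH2Cl2, −20 °C; then DBU, rt
Reagents that add atoms: none
Why: The secondary C7 hydroxyl is mesylated selectively beside the two tertiary hydroxyls, and the C8 alkoxide then displaces the mesylate in a 3-exo-tet SN2 closure with inversion at C7 (Williamson-type epoxide formation), turning the 7R,8R diol into the 7S,8R cis-oxirane of the target.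

## Compound list

1 | (R)-(+)-α-terpineol, 2-[(1R)-4-methylcyclohex-3-en-1-yl]propan-2-ol | CC1=CC[C@@H](CC1)C(C)(C)O | starting material
2 | triethyl({2-[(1R)-4-methylcyclohex-3-en-1-yl]propan-2-yl}oxy)silane | CC1=CC[C@@H](CC1)C(C)(C)O[Si](CC)(CC)CC | intermediate
3 | ozonide of 2 (1,2,4-trioxolane bridging the two former olefin carbons; mixture at the two acetal carbons; R at the carbon bearing the silyloxypropyl group) | CC12CC[C@H](CC(OO1)O2)C(C)(C)O[Si](CC)(CC)CC | intermediate
4 | (3R)-6-oxo-3-{2-[(triethylsilyl)oxy]propan-2-yl}heptanal | O=CC[C@@H](CCC(C)=O)C(C)(C)O[Si](CC)(CC)CC | intermediate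
5 | ethyl (2Z,5R)-2-methyl-8-oxo-5-{2-[(triethylsilyl)oxy]propan-2-yl}non-2-enoate | CCOC(=O)/C(C)=C\C[C@@H](CCC(C)=O)C(C)(C)O[Si](CC)(CC)CC | intermediate
6 | lithium enolate of 5 (terminal enolate of the methyl ketone, CH2=C(OLi)–) | CCOC(=O)/C(C)=C\C[C@@H](CCC(=C)O[Li])C(C)(C)O[Si](CC)(CC)CC | intermediate
7 | ethyl (2Z,5R)-2-methyl-5-{2-[(triethylsilyl)oxy]propan-2-yl}-8-{[(trifluoromethyl)sulfonyl]oxy}nona-2,8-dienoate | CCOC(=O)/C(C)=C\C[C@@H](CCC(=C)OS(=O)(=O)C(F)(F)F)C(C)(C)O[Si](CC)(CC)CC | intermediate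
8 | (5R,7Z)-9-hydroxy-8-methyl-5-{2-[(triethylsilyl)oxy]propan-2-yl}nona-1,7-dien-2-yl trifluoromethanesulfonate | OC/C(C)=C\C[C@@H](CCC(=C)OS(=O)(=O)C(F)(F)F)C(C)(C)O[Si](CC)(CC)CC | intermediate
9 | (5R,7Z)-9-bromo-8-methyl-5-{2-[(triethylsilyl)oxy]propan-2-yl}nona-1,7-dien-2-yl trifluoromethanesulfonate | BrC/C(C)=C\C[C@@H](CCC(=C)OS(=O)(=O)C(F)(F)F)C(C)(C)O[Si](CC)(CC)CC | intermediate
10 | (5R,7Z)-8-methyl-5-{2-[(triethylsilyl)oxy]propan-2-yl}dodeca-1,7-dien-10-yn-2-yl trifluoromethanesulfonate | CC#CC/C(C)=C\C[C@@H](CCC(=C)OS(=O)(=O)C(F)(F)F)C(C)(C)O[Si](CC)(CC)CC | intermediate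
11 | lithium acetylide of 12 (lithium on C1 of the dodecenediyne) | CC#CC/C(C)=C\C[C@@H](CCC#C[Li])C(C)(C)O[Si](CC)(CC)CC | intermediate
12 | triethyl({2-[(5R,7Z)-8-methyldodec-7-ene-1,10-diyn-5-yl]propan-2-yl}oxy)silane (fragment A) | CC#CC/C(C)=C\C[C@@H](CCC#C)C(C)(C)O[Si](CC)(CC)CC | intermediate
13 | (2E)-3-methylpent-2-en-4-yn-1-ol | C#C/C(C)=C/CO | starting material
14 | [(2S,3S)-3-ethynyl-3-methyloxiran-2-yl]methanol | OC[C@@H]1O[C@]1(C#C)C | intermediate
15 | (3R)-3-methylpent-4-yne-1,3-diol | O[C@](C#C)(C)CCO | intermediate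
16 | (3R)-3-methyl-1,3-bis[(triethylsilyl)oxy]pent-4-yne | CC[Si](CC)(CC)O[C@](C#C)(C)CCO[Si](CC)(CC)CC | intermediate
17 | lithium acetylide of 16 | CC[Si](CC)(CC)O[C@](C#C[Li])(C)CCO[Si](CC)(CC)CC | intermediate
18 | (3R)-3-methyl-1,3-bis[(triethylsilyl)oxy]hex-4-yne | CC[Si](CC)(CC)O[C@](C#CC)(C)CCO[Si](CC)(CC)CC | intermediate
19 | (3R)-3-methyl-3-[(triethylsilyl)oxy]hex-4-ynal (fragment B) | CC[Si](CC)(CC)O[C@](C#CC)(C)CC=O | intermediate
20 | bromomagnesium acetylide of 12 (MgBr on C1 of the dodecenediyne) | CC#CC/C(C)=C\C[C@@H](CCC#C[Mg]Br)C(C)(C)O[Si](CC)(CC)CC | intermediate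
21 | (4R,6RS,11R,13Z)-4,14-dimethyl-4-[(triethylsilyl)oxy]-11-{2-[(triethylsilyl)oxy]propan-2-yl}octadec-13-ene-2,7,16-triyn-6-ol | CC#CC/C(C)=C\C[C@@H](CCC#CC(O)C[C@@](C)(O[Si](CC)(CC)CC)C#CC)C(C)(C)O[Si](CC)(CC)CC | intermediate
22 | (4R,11R,13Z)-4,14-dimethyl-4-[(triethylsilyl)oxy]-11-{2-[(triethylsilyl)oxy]propan-2-yl}octadec-13-ene-2,7,16-triyn-6-one | CC#CC/C(C)=C\C[C@@H](CCC#CC(=O)C[C@@](C)(O[Si](CC)(CC)CC)C#CC)C(C)(C)O[Si](CC)(CC)CC | intermediate
23 | (4R,6R,11R,13Z)-4,14-dimethyl-4-[(triethylsilyl)oxy]-11-{2-[(triethylsilyl)oxy]propan-2-yl}octadec-13-ene-2,7,16-triyn-6-ol | CC#CC/C(C)=C\C[C@@H](CCC#C[C@H](O)C[C@@](C)(O[Si](CC)(CC)CC)C#CC)C(C)(C)O[Si](CC)(CC)CC | intermediate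
24 | sodium alkenylaluminate of 23 (five-membered ring O–C10–C11=C12–Al, two 2-methoxyethoxy groups on aluminium) | [Na+].CC#CC/C(C)=C\C[C@@H](CCC1=C[C@@H](C[C@@](C)(O[Si](CC)(CC)CC)C#CC)O[Al-]1(OCCOC)OCCOC)C(C)(C)O[Si](CC)(CC)CC | intermediate
25 | (4R,6R,7Z,11R,13Z)-8-iodo-4,14-dimethyl-4-[(triethylsilyl)oxy]-11-{2-[(triethylsilyl)oxy]propan-2-yl}octadeca-7,13-diene-2,16-diyn-6-ol | CC#CC/C(C)=C\C[C@@H](CC/C(I)=C/[C@H](O)C[C@@](C)(O[Si](CC)(CC)CC)C#CC)C(C)(C)O[Si](CC)(CC)CC | intermediate
26 | (4R,6R,7E,11R,13Z)-4,8,14-trimethyl-4-[(triethylsilyl)oxy]-11-{2-[(triethylsilyl)oxy]propan-2-yl}octadeca-7,13-diene-2,16-diyn-6-ol | CC#CC/C(C)=C\C[C@@H](CC/C(C)=C/[C@H](O)C[C@@](C)(O[Si](CC)(CC)CC)C#CC)C(C)(C)O[Si](CC)(CC)CC | intermediate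
27 | (4R,6R,7E,11R,13Z)-4,8,14-trimethyl-4-[(triethylsilyl)oxy]-11-{2-[(triethylsilyl)oxy]propan-2-yl}octadeca-7,13-diene-2,16-diyn-6-yl acetate | CC#CC/C(C)=C\C[C@@H](CC/C(C)=C/[C@H](OC(C)=O)C[C@@](C)(O[Si](CC)(CC)CC)C#CC)C(C)(C)O[Si](CC)(CC)CC | intermediate
28 | (1R,3Z,8R,10R,11E)-8,15-bis[(triethylsilyl)oxy]cembra-3,11-dien-6-yn-10-yl acetate | CC(=O)O[C@H]1/C=C(\C)CC[C@@H](C(C)(C)O[Si](CC)(CC)CC)C/C=C(/C)CC#C[C@](C)(O[Si](CC)(CC)CC)C1 | intermediate
29 | (1R,3Z,8R,10R,11E)-8,15-dihydroxycembra-3,11-dien-6-yn-10-yl acetate | CC(=O)O[C@H]1/C=C(\C)CC[C@@H](C(C)(C)O)C/C=C(/C)CC#C[C@](C)(O)C1 | intermediate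
30 | (1R,3Z,6Z,8R,10R,11E)-15-hydroxy-7,8-(carbonyldioxy)cembra-3,6,11-trien-10-yl acetate (cyclic carbonate across O7 and O8, enol carbonate olefin C6=C7) | CC(=O)O[C@H]1/C=C(\C)CC[C@@H](C(C)(C)O)C/C=C(/C)C/C=C2\OC(=O)O[C@]2(C)C1 | intermediate
31 | (1R,3Z,8R,10R,11E)-8,15-dihydroxy-7-oxocembra-3,11-dien-10-yl acetate | CC(=O)O[C@H]1/C=C(\C)CC[C@@H](C(C)(C)O)C/C=C(/C)CCC(=O)[C@](C)(O)C1 | intermediate
32 | (1R,3Z,7R,8R,10R,11E)-7,8,15-trihydroxycembra-3,11-dien-10-yl acetate | CC(=O)O[C@H]1/C=C(\C)CC[C@@H](C(C)(C)O)C/C=C(/C)CC[C@@H](O)[C@](C)(O)C1 | intermediate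
33 | (1R,3Z,7R,8R,10R,11E)-8,15-dihydroxy-7-[(methylsulfonyl)oxy]cembra-3,11-dien-10-yl acetate | CC(=O)O[C@H]1/C=C(\C)CC[C@@H](C(C)(C)O)C/C=C(/C)CC[C@@H](OS(C)(=O)=O)[C@](C)(O)C1 | intermediate
34 | (1R,3Z,7S,8R,10R,11E)-7,8-epoxy-15-hydroxycembra-3,11-dien-10-yl acetate | CC(=O)O[C@H]1/C=C(\C)CC[C@@H](C(C)(C)O)C/C=C(/C)CC[C@@H]2O[C@]2(C)C1 | target

## Step count and risks

Total step count: 24. Longest linear sequence: 19 steps (steps 1–8 and 14–24); steps 9–13 form the side branch to fragment B.

**Risk 1, step 20 (ring-closing alkyne metathesis).** The alkylidyne may load only at the unhindered C6 alkyne and stall at the neopentyl-type, silyloxy-flanked C7 alkyne, so that acyclic dimerisation outruns closure of the 14-membered cycloalkyne. The fallback forms the triple bond between two fragments and closes the ring elsewhere by known chemistry; it sets out from 9 and 16 and comes back to the route at 28. Terminal alkyne 16 is coupled with allylic bromide 9 (CuI, NaI, K2CO3, DMF, rt; copper-mediated alkynylation of an allylic halide) to give the skipped enyne F1, which already holds the C6≡C7 bond. Elimination of the enol triflate (LiN(iPr)2, THF, −78 °C) gives the terminal alkyne F2. Zirconium-catalysed carboalumination (AlMe3, Cp2ZrCl2, CH2Cl2) followed by iodine gives the E vinyl iodide F3. Swern oxidation of the primary silyl ether gives the iodo aldehyde F4. An intramolecular Nozaki–Hiyama–Kishi reaction (CrCl2, NiCl2 cat., DMSO/THF, high dilution) closes the 14-membered ring at C10–C11 to the ring allylic alcohol F5 as a C10 epimer mixture. Dess–Martin oxidation gives the ring enone F6, Corey–Bakshi–Shibata reduction with the S oxazaborolidine gives the 10R alcohol F7, and acetylation (Ac2O, pyridine) gives 28.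

**Risk 2, step 22 (carbon dioxide-relayed hydration).** Carboxylative cyclisation of a dialkyl-substituted ring alkyne may be slow, and the amidine base in wet medium may cleave or shift the allylic acetate or trigger an α-ketol rearrangement of the acyloin. The fallback sets out from 29 and comes back at 31. Hydroxyl-directed trans-hydrostannation ([Cp*RuCl]4 cat., Bu3SnH, CH2Cl2, rt), in which hydrogen bonding of the C8 hydroxyl to the chloride ligand places tin on the proximal carbon C7, gives the alkenylstannane F8. Copper-mediated oxidative destannylation (Cu(OAc)2, Et3N, DMSO, rt, aqueous work-up) then converts the C7–Sn bond into the C7 carbonyl and gives 31 under conditions free of strong base.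

**Risk 3, step 23 (ketone reduction).** Facial discrimination may be poor, for instance through uncatalysed hydride delivery from a borate at the neighbouring C8 oxygen, so that the 7S epimer forms. The fallback accepts that epimer and closes the oxirane with net retention; it sets out from 31 and comes back at 34. Chelation-controlled reduction with Zn(BH4)2 (Et2O, −20 °C), expected to attack anti to the ring methylene C9, gives the 7S,8R diol F9. MeC(OMe)3 with pyridinium p-toluenesulfonate gives the cyclic orthoacetate F10. Me3SiCl opens the derived acetoxonium ion at the tertiary C8 with inversion to give the chloro acetate F11. K2CO3 in MeOH removes both acetyl groups, and the C7 alkoxide displaces chloride with a second inversion at C8 to give the deacetyl epoxide F12. Selective acetylation of the secondary C10 hydroxyl (Ac2O, pyridine, 0 °C) gives 34. Any 7S diol formed in step 23 itself can be processed the same way, so neither epimer is lost.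

## Further compounds

F1 | step 20 | skipped enyne from 9 and 16: (cembrane locants) 1R,3Z,8R; C5–C6≡C7 linkage, enol triflate at C12, triethylsilyl ethers on O8, O10 and O15 | CC[Si](CC)(CC)OCC[C@@](C)(O[Si](CC)(CC)CC)C#CC/C(C)=C\C[C@@H](CCC(=C)OS(=O)(=O)C(F)(F)F)C(C)(C)O[Si](CC)(CC)CC
F2 | step 20 | terminal alkyne from F1 (C11≡C12 with hydrogen on C11) | CC[Si](CC)(CC)OCC[C@@](C)(O[Si](CC)(CC)CC)C#CC/C(C)=C\C[C@@H](CCC#C)C(C)(C)O[Si](CC)(CC)CC
F3 | step 20 | E vinyl iodide from F2 (iodine on C11, methyl C20 on C12) | CC[Si](CC)(CC)OCC[C@@](C)(O[Si](CC)(CC)CC)C#CC/C(C)=C\C[C@@H](CC/C(C)=C/I)C(C)(C)O[Si](CC)(CC)CC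
F4 | step 20 | iodo aldehyde from F3 (C10 aldehyde) | O=CC[C@@](C)(O[Si](CC)(CC)CC)C#CC/C(C)=C\C[C@@H](CC/C(C)=C/I)C(C)(C)O[Si](CC)(CC)CC
F5 | step 20 | (1R,3Z,8R,11E)-8,15-bis[(triethylsilyl)oxy]cembra-3,11-dien-6-yn-10-ol, C10 epimers | OC1/C=C(\C)CC[C@@H](C(C)(C)O[Si](CC)(CC)CC)C/C=C(/C)CC#C[C@](C)(O[Si](CC)(CC)CC)C1
F6 | step 20 | (1R,3Z,8R,11E)-8,15-bis[(triethylsilyl)oxy]cembra-3,11-dien-6-yn-10-one | O=C1/C=C(\C)CC[C@@H](C(C)(C)O[Si](CC)(CC)CC)C/C=C(/C)CC#C[C@](C)(O[Si](CC)(CC)CC)C1
F7 | step 20 | (1R,3Z,8R,10R,11E)-8,15-bis[(triethylsilyl)oxy]cembra-3,11-dien-6-yn-10-ol | O[C@H]1/C=C(\C)CC[C@@H](C(C)(C)O[Si](CC)(CC)CC)C/C=C(/C)CC#C[C@](C)(O[Si](CC)(CC)CC)C1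
F8 | step 22 | (1R,3Z,6Z,8R,10R,11E)-8,15-dihydroxy-7-(tributylstannyl)cembra-3,6,11-trien-10-yl acetate | CC(=O)O[C@H]1/C=C(\C)CC[C@@H](C(C)(C)O)C/C=C(/C)C/C=C(\[Sn](CCCC)(CCCC)CCCC)[C@](C)(O)C1
F9 | step 23 | (1R,3Z,7S,8R,10R,11E)-7,8,15-trihydroxycembra-3,11-dien-10-yl acetate | CC(=O)O[C@H]1/C=C(\C)CC[C@@H](C(C)(C)O)C/C=C(/C)CC[C@H](O)[C@](C)(O)C1
F10 | step 23 | cyclic orthoacetate of F9 (2-methoxy-2-methyl-1,3-dioxolane across O7 and O8) | CC(=O)O[C@H]1/C=C(\C)CC[C@@H](C(C)(C)O)C/C=C(/C)CC[C@@H]2OC(C)(OC)O[C@]2(C)C1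
F11 | step 23 | (1R,3Z,7S,8S,10R,11E)-8-chloro-15-hydroxycembra-3,11-diene-7,10-diyl diacetate | CC(=O)O[C@H]1/C=C(\C)CC[C@@H](C(C)(C)O)C/C=C(/C)CC[C@H](OC(C)=O)[C@@](C)(Cl)C1
F12 | step 23 | (1R,3Z,7S,8R,10R,11E)-7,8-epoxycembra-3,11-diene-10,15-diol | O[C@H]1/C=C(\C)CC[C@@H](C(C)(C)O)C/C=C(/C)CC[C@@H]2O[C@]2(C)C1
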